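The alpha run and the delta run both stood at 73.2% of target at 8.00 min, although the delta run held more capture agent, 0.041 M against 0.018 M.

in all of them: substrate 0.54 M

|  | capture agent | remark | time |
|---|---|---|---|
| alpha | 0.018 M | run made earlier |  |
| delta | 0.041 M | run made earlier |  |
| autumn | 0.0270 M |  | 15 min |
| spring | 0.0270 M |  | 12 min |

| run | time / min | target / % |
|---|---|---|
| alpha | 2.00 | 14.1 |
| alpha | 4.00 | 38.5 |
| alpha | 5.00 | 51.1 |
| alpha | 8.00 | 73.2 |
| delta | 2.00 | 12.9 |
| delta | 4.00 | 38.7 |
| delta | 5.00 | 49.6 |
| delta | 8.00 | 73.2 |

(standard deviation of a reading: 0.5 percentage points)

* which of the two there is more of at the end, autumn (trapped intermediate / target)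
* which of the two there is more of at the end, spring (trapped intermediate / target)
* amount of target at the end, in percent of the substrate charged, autumn
* amount of target at the end, in percent of the substrate charged, spring

1. Capture agent. By hand, complete trapping would take 3.33% of the substrate in the alpha run and 7.59% in the delta run, a gap of 4.3 percentage points. The readings at 8.00 min show no such gap, and their scatter is 0.5 points. So the alpha curve serves for autumn and spring, whose 0.0270 M lies between the two charges. Their charge holds the trapped intermediate to at most 5.00% of the substrate.

2. Time. The part of the substrate not yet target falls in the alpha run from 48.9% at 5.00 min to 26.8% at 8.00 min. Taken as first-order, this fall gives the tail rate, the constant at which the missing part shrinks late in a run. It reads 0.200 min⁻¹.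

3. Reckoning. Carried forward from 8.00 min, the tail rate gives 88.0% of target in spring at 12 min and 93.4% in autumn at 15 min. Both are more than the trapped intermediate can reach.

4. Forecast. It names target for autumn and target for spring, with 94% and 89.5% of target, because “trapping barely competes”. Its values stand above this reckoning by 0.60 points in autumn and 1.5 points in spring.

5. Result. Autumn gives 93.4% of target against 0.494% of trapped intermediate, and spring gives 88.0% against 0.467%, so target is the one of the two the forecast named in each flask. Both amounts of target lie below the forecast's values, by 0.60 points in autumn and 1.5 points in spring.

    substrate → intermediate A (k = 0.0330 s⁻¹)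
    intermediate A → intermediate B (k = 0.00350 s⁻¹)
    intermediate B → target (k = 0.0160 s⁻¹)
    intermediate B + capture agent → trapped intermediate (k = 0.00330 L mol⁻¹ s⁻¹)

In spring at 12.0 min, intermediate B goes to target 200 times as fast as to trapped intermediate, and the trapping step makes no difference to the target within the scatter. Intermediate A still holds 9.00% there, and its step, the rate-limiting step, has the smallest first-order constant.

The tail rate, run back from 8.00 min to spring at 3.0 min, gives 27.2% of target. That flask holds 26.7%, with 59.3% as intermediate A.

The data are calculated for an exercise; the scatter is artificial.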